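No single percentage of L can serve both earlier runs: at 90.0 s alder holds 15.5 % of its Z, and maple, charged with more Z, holds 10.8 %.

all flasks: J 1.7 mM (held)
- alder: Z 8.5 mM; run made earlier
- maple: Z 13 mM; run made earlier
- flask: Z 17 mM; time 2.5 min

- alder (time / s: L / %): 12.0: 0.6; 30.0: 2.5; 60.0: 9.2; 90.0: 15.5
- maple (time / s: L / %): 12.0: 1.0; 30.0: 3.3; 60.0: 7.6; 90.0: 10.8

(each reading ± 1 percentage point)

* the L standing at 2.5 min, as a percentage of the Z charged
* the change that raises the amount of L at 2.5 min, in percent of the Z charged most ("none" if none brings more than 2 percentage points) (green / blue / red / ochre / none)
* amount of L at 2.5 min, in percent of the Z charged, after blue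

- as a solid, counted per litre of solution: Z
- at the start none of Z is in solution
- at the start none of J is in solution

- green: doubling the solubility of Z, all else as stated
- blue: doubling the saturation concentration of J, all else as stated
- red: doubling the dissolution coefficient of Z, all else as stated
- ochre: doubling the transfer coefficient of J, all else as stated

Counted as concentration, the two runs lie close at that time, 1.32 mM in alder against 1.40 mM in maple. Between 30.0 s and 90.0 s, L climbs at 0.0184 mM s⁻¹ in alder and 0.0163 mM s⁻¹ in maple, so within these readings the slope does not follow the charge: it looks zero-order in Z. Time and charge then fold into one number, the reach, which is the share of the charge that such a steady rate can turn into L in the time, maple's rate times time over charge. For the flask it comes to 14.3 %, and this reckoning commits to that value.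

One number is not enough everywhere. At 30.0 s the reach of alder is 5.74 %, above the reading of 2.5 %, so it misses the slow start of that run. It also names no step, so it gives no ground for choosing among the changes.

The forecast gives 14.5 % from the same readings, chooses blue and expects 27 % after it, holding that “Doubling J saturation doubles the rate under either limit”.

The flask holds 14.7 % of L against a reach of 14.3 %. The best change is green, with a gain of 11 percentage points, while blue gains 2.5 points and ends at 17.1 %.

    G + L → Q (k = 2.80 M⁻¹ s⁻¹)
    Z ⇌ E, rate k2*(cs2 - [E]) while solid is left; crystals form when [E] > cs2 (solubility = 16.0 mM, k = 0.00350 s⁻¹)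
    E + G ⇌ L (K = 14000 M⁻¹, k = 10.0 M⁻¹ s⁻¹)
    L ⇌ X (K = 4.70, k = 0.00520 s⁻¹)
    J ⇌ G, rate k5*(csat - [G]) (kL = 0.0740 s⁻¹)

In the flask, by the asked time, the going into solution of Z can deliver at most 49.4 % of the charge into a solution kept empty, less than the 111 % from the passage of J into G. For the same flask left until 1.5 min, the reach is 8.60 %, and that flask holds 8.37 % of L.

Readings and results were computed for substances that don't exist.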